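## Retrosynthetic overview

- The target is a (2S)-flavanone joined by a C6–O–C4' diaryl ether to apigenin. The strategy rests on ring C of the flavanone: C4a–C4 and C8a–O1 are ortho neighbours on the trioxygenated ring A, and they are bridged by C3–C2, where C2 carries a para-oxygenated aryl group. This is the pattern left by an ortho-quinone methide adding to a styrene.
- Ring C is cut at C3–C4 and O1–C2. This gives a ring A salicylaldehyde, used as its 4-methoxy ortho-quinone methide cation, and 4-(benzyloxy)styrene. C4 arrives as a benzylic methyl ether (alcohol oxidation level) and is taken to the ketone by solvolysis and oxidation; BCl3 then frees the phenols.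
- The salicylaldehyde comes from ortho-formylation of a symmetric 3,5-dimethoxy-4-aryloxyphenol. That phenol is made from syringaldehyde by SNAr O-arylation and Baeyer–Villiger oxidation, done before the flavone is built so that no aldehyde is present in the Claisen condensation.
- Order of ring formation: first the pyranone ring of the flavone (Claisen condensation, cyclodehydration), then ring C of the flavanone in the key step.

Key step: step 8

Remark: the sense of induction of the chiral acid cannot be assigned in advance, so the catalyst antipode that delivers the 2S product is to be chosen in a first screen. C4 of the cycloadduct (expected cis, 4S) is a transient centre that does not reach the target.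

## Route

Step 1
Reactants: 1 2,4,6-trihydroxyacetophenone
Product: 2 1-[2,4-bis(benzyloxy)-6-hydroxyphenyl]ethanone
Conditions: BnBr (2.1 equiv), K2CO3 (2.2 equiv), DMF, rt
Reagents that add atoms: benzyl bromide, BrCc1ccccc1
Why: Williamson etherification, in which the hydroxyl hydrogen-bonded to the acetyl carbonyl is the least nucleophilic, so the two non-chelated phenols should be benzylated selectively.

Step 2
Reactants: 3 syringaldehyde (4-hydroxy-3,5-dimethoxybenzaldehyde); 4 methyl 4-fluorobenzoate
Product: 5 methyl 4-(4-formyl-2,6-dimethoxyphenoxy)benzoate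
Conditions: Cs2CO3 (1.5 equiv), 4 (1.5 equiv), DMSO, 120 °C, N2
Reagents that add atoms: none
Why: SNAr displacement of fluoride, activated by the para ester, by the cesium phenoxide of a non-enolisable aldehyde in a dipolar aprotic solvent.

Step 3
Reactants: 5 methyl 4-(4-formyl-2,6-dimethoxyphenoxy)benzoate
Product: 7 methyl 4-(4-hydroxy-2,6-dimethoxyphenoxy)benzoate, via aryl formate 6 (not isolated)
Conditions: mCPBA (1.5 equiv), CH2Cl2, rt; NaHCO3 wash; then K2CO3 (cat.), MeOH, rt
Reagents that add atoms: 3-chloroperbenzoic acid, OOC(=O)c1cccc(Cl)c1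
Why: Baeyer–Villiger (Dakin-type) oxidation, in which the electron-rich para-aryloxy aryl group migrates in preference to hydrogen; methanolysis of the formate then leaves the methyl ester unchanged.

Step 4
Reactants: 2 1-[2,4-bis(benzyloxy)-6-hydroxyphenyl]ethanone; 7 methyl 4-(4-hydroxy-2,6-dimethoxyphenoxy)benzoate
Product: 8 1-[2,4-bis(benzyloxy)-6-hydroxyphenyl]-3-[4-(4-hydroxy-2,6-dimethoxyphenoxy)phenyl]propane-1,3-dione
Conditions: LiN(SiMe3)2 (4.5 equiv), THF, −78 °C → rt; aq. HCl
Reagents that add atoms: none
Why: crossed Claisen condensation of the ketone dianion with the methyl ester; the remote phenol only consumes one further equivalent of base as a spectator lithium phenoxide, as in the polyanion variant of flavone synthesis.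

Step 5
Reactants: 8 1-[2,4-bis(benzyloxy)-6-hydroxyphenyl]-3-[4-(4-hydroxy-2,6-dimethoxyphenoxy)phenyl]propane-1,3-dione
Product: 9 5,7-bis(benzyloxy)-4'-(4-hydroxy-2,6-dimethoxyphenoxy)flavone
Conditions: NaOAc, AcOH, 100 °C
Reagents that add atoms: none
Why: cyclodehydration of an ortho-hydroxy-1,3-diketone to the 4H-chromen-4-one under buffered acid, mild enough to keep the benzyl ethers.

Step 6
Reactants: 9 5,7-bis(benzyloxy)-4'-(4-hydroxy-2,6-dimethoxyphenoxy)flavone
Product: 10 5,7-bis(benzyloxy)-4'-(3-formyl-4-hydroxy-2,6-dimethoxyphenoxy)flavone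
Conditions: MgCl2 (3 equiv), Et3N (6 equiv), (CH2O)n (8 equiv), THF, reflux; aq. HCl
Reagents that add atoms: paraformaldehyde (as formaldehyde), C=O
Why: magnesium phenoxide-directed ortho-formylation (Casnati–Skattebøl); the phenol is symmetric, so both ortho positions give the same aldehyde, and the deactivated magnesium salicylaldehydate should not react a second time.

Step 7
Reactants: 11 4-(benzyloxy)benzaldehyde
Product: 12 4-(benzyloxy)styrene
Conditions: Ph3PCH3Br (1.3 equiv), KOt-Bu (1.25 equiv), THF, 0 °C → rt
Reagents that add atoms: methyltriphenylphosphonium bromide, C[P+](c1ccccc1)(c1ccccc1)c1ccccc1.[Br-]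
Why: Wittig methylenation of an aromatic aldehyde with the non-stabilised ylide; no stereochemical issue arises.

Step 8
Reactants: 10 5,7-bis(benzyloxy)-4'-(3-formyl-4-hydroxy-2,6-dimethoxyphenoxy)flavone; 12 4-(benzyloxy)styrene
Product: 15 (2S,4S)-2-[4-(benzyloxy)phenyl]-6-{4-[5,7-bis(benzyloxy)-4-oxo-4H-chromen-2-yl]phenoxy}-4,5,7-trimethoxychromane, via dimethyl acetal 13 (not isolated), via oxocarbenium ion 14 (not isolated)
Conditions: HC(OMe)3 (1.5 equiv), chiral imidodiphosphorimidate acid HN[P(=NSO2CF3)(O2-BINOL-3,3'-Ar2)]2 with Ar = 3,5-(CF3)2C6H3 (5 mol%, antipode and Ar to be screened), CH2Cl2, 0 °C, 1 h; then 12 (1.5 equiv) added slowly, −40 °C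
Reagents that add atoms: trimethyl orthoformate, COC(OC)OC
Why: Proposed new method: acid-catalysed exchange with the orthoformate gives acetal 13, which the chiral acid ionises to the 2-hydroxyaryl oxocarbenium ion 14 (an O-protonated 4-methoxy ortho-quinone methide stabilised by the three oxygens of ring A) held as a contact ion pair with the imidodiphosphorimidate anion; the terminal carbon of styrene 12 attacks C4 and the para-benzyloxybenzyl cation so formed is captured by the free phenol oxygen, so ring C closes by an asynchronous inverse-demand (4+2) cycloaddition (C3–C4 first, then O1–C2 by six-membered cation–phenol collapse). The closest known reaction type is the achiral Brønsted- or Lewis-acid-promoted hetero-Diels–Alder of salicylaldehyde/orthoformate-derived ortho-quinone methides with styrenes to cis-2-aryl-4-alkoxychromans, together with enantioselective additions to ortho-quinone methides under chiral phosphoric-acid-type catalysis. C2 is set by the chiral counter-anion, which shields one face of the ion pair during bond formation (antipode chosen for 2S); C4 follows from the endo, cis-2,4 approach and is expected 4S, but it is erased in step 10. Regiochemistry is secured by polarity (styrene CH2 to the cationic C4, benzylic carbon to oxygen) and by the fact that the only free hydroxyl of 10 is the one ortho to the formyl group; the flavone enone and the benzyl ethers are not nucleophilic enough to compete. The step needs facial control at C2 only, and low temperature with slow addition of 12 is meant to suppress cationic oligomerisation of the styrene and re-ionisation of the product at C4 or at O1–C2.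

Step 9
Reactants: 15 (2S,4S)-2-[4-(benzyloxy)phenyl]-6-{4-[5,7-bis(benzyloxy)-4-oxo-4H-chromen-2-yl]phenoxy}-4,5,7-trimethoxychromane
Product: 16 (2S)-2-[4-(benzyloxy)phenyl]-6-{4-[5,7-bis(benzyloxy)-4-oxo-4H-chromen-2-yl]phenoxy}-5,7-dimethoxychroman-4-ol (C4 epimers)
Conditions: aq. HCl (0.5 M)–THF (1:4), dilute, rt
Reagents that add atoms: water, O
Why: SN1 solvolysis, in which the C4 methyl ether ionises to a benzylic cation stabilised by O1, 5-OMe and 7-OMe and is captured by water in large excess; C2 is not involved and both C4 epimers are carried on.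

Step 10
Reactants: 16 (2S)-2-[4-(benzyloxy)phenyl]-6-{4-[5,7-bis(benzyloxy)-4-oxo-4H-chromen-2-yl]phenoxy}-5,7-dimethoxychroman-4-ol (C4 epimers)
Product: 17 (2S)-2-[4-(benzyloxy)phenyl]-6-{4-[5,7-bis(benzyloxy)-4-oxo-4H-chromen-2-yl]phenoxy}-5,7-dimethoxychroman-4-one
Conditions: Dess–Martin periodinane (1.5 equiv), NaHCO3, CH2Cl2, 0 °C → rt
Reagents that add atoms: none
Why: Dess–Martin oxidation of a secondary benzylic alcohol under buffered, non-basic conditions; both C4 epimers converge on the ketone, no free phenol is present, and C2 should not open to the chalcone.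

Step 11
Reactants: 17 (2S)-2-[4-(benzyloxy)phenyl]-6-{4-[5,7-bis(benzyloxy)-4-oxo-4H-chromen-2-yl]phenoxy}-5,7-dimethoxychroman-4-one
Product: 18 (2S)-6-[4-(5,7-dihydroxy-4-oxo-4H-chromen-2-yl)phenoxy]-5-hydroxy-2-(4-hydroxyphenyl)-7-methoxychroman-4-one (target)
Conditions: BCl3 (10 equiv), C6HMe5 (10 equiv), CH2Cl2, −78 → 0 °C; H2O quench
Reagents that add atoms: none
Why: Lewis-acid dealkylation, in which BCl3 chelated to the C4 carbonyl cleaves the peri 5-OMe and removes the three benzyl ethers with pentamethylbenzene as cation scavenger; the non-chelated 7-OMe and the diaryl ether should survive at low temperature, and the medium is not basic, so C2 is not epimerised through the chalcone.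

## Compound list

1 | 2,4,6-trihydroxyacetophenone | CC(=O)c1c(O)cc(O)cc1O | starting material
2 | 1-[2,4-bis(benzyloxy)-6-hydroxyphenyl]ethanone | CC(=O)c1c(O)cc(OCc2ccccc2)cc1OCc1ccccc1 | intermediate
3 | syringaldehyde | COc1cc(C=O)cc(OC)c1O | starting material
4 | methyl 4-fluorobenzoate | COC(=O)c1ccc(F)cc1 | starting material
5 | methyl 4-(4-formyl-2,6-dimethoxyphenoxy)benzoate | COC(=O)c1ccc(Oc2c(OC)cc(C=O)cc2OC)cc1 | intermediate
6 | methyl 4-[4-(formyloxy)-2,6-dimethoxyphenoxy]benzoate (aryl formate) | COC(=O)c1ccc(Oc2c(OC)cc(OC=O)cc2OC)cc1 | intermediate (not isolated)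
7 | methyl 4-(4-hydroxy-2,6-dimethoxyphenoxy)benzoate | COC(=O)c1ccc(Oc2c(OC)cc(O)cc2OC)cc1 | intermediate
8 | 1-[2,4-bis(benzyloxy)-6-hydroxyphenyl]-3-[4-(4-hydroxy-2,6-dimethoxyphenoxy)phenyl]propane-1,3-dione | O=C(CC(=O)c1ccc(Oc2c(OC)cc(O)cc2OC)cc1)c1c(O)cc(OCc2ccccc2)cc1OCc1ccccc1 | intermediate
9 | 5,7-bis(benzyloxy)-4'-(4-hydroxy-2,6-dimethoxyphenoxy)flavone | COc1cc(O)cc(OC)c1Oc1ccc(-c2cc(=O)c3c(OCc4ccccc4)cc(OCc4ccccc4)cc3o2)cc1 | intermediate
10 | 5,7-bis(benzyloxy)-4'-(3-formyl-4-hydroxy-2,6-dimethoxyphenoxy)flavone | O=Cc1c(O)cc(OC)c(Oc2ccc(-c3cc(=O)c4c(OCc5ccccc5)cc(OCc5ccccc5)cc4o3)cc2)c1OC | intermediate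
11 | 4-(benzyloxy)benzaldehyde | O=Cc1ccc(OCc2ccccc2)cc1 | starting material
12 | 4-(benzyloxy)styrene | C=Cc1ccc(OCc2ccccc2)cc1 | intermediate
13 | dimethyl acetal of 10 | COC(OC)c1c(O)cc(OC)c(Oc2ccc(-c3cc(=O)c4c(OCc5ccccc5)cc(OCc5ccccc5)cc4o3)cc2)c1OC | intermediate (not isolated)
14 | 2-hydroxyaryl(methoxy)carbenium ion from 13 (O-protonated 4-methoxy ortho-quinone methide, paired with the catalyst anion) | C[O+]=Cc1c(O)cc(OC)c(Oc2ccc(-c3cc(=O)c4c(OCc5ccccc5)cc(OCc5ccccc5)cc4o3)cc2)c1OC | intermediate (not isolated)
15 | (2S,4S)-2-[4-(benzyloxy)phenyl]-6-{4-[5,7-bis(benzyloxy)-4-oxo-4H-chromen-2-yl]phenoxy}-4,5,7-trimethoxychromane | COc1cc2c(c(OC)c1Oc1ccc(-c3cc(=O)c4c(OCc5ccccc5)cc(OCc5ccccc5)cc4o3)cc1)[C@@H](OC)C[C@@H](c1ccc(OCc3ccccc3)cc1)O2 | intermediate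
16 | (2S)-2-[4-(benzyloxy)phenyl]-6-{4-[5,7-bis(benzyloxy)-4-oxo-4H-chromen-2-yl]phenoxy}-5,7-dimethoxychroman-4-ol, C4 epimers | COc1cc2c(c(OC)c1Oc1ccc(-c3cc(=O)c4c(OCc5ccccc5)cc(OCc5ccccc5)cc4o3)cc1)C(O)C[C@@H](c1ccc(OCc3ccccc3)cc1)O2 | intermediate
17 | (2S)-2-[4-(benzyloxy)phenyl]-6-{4-[5,7-bis(benzyloxy)-4-oxo-4H-chromen-2-yl]phenoxy}-5,7-dimethoxychroman-4-one | COc1cc2c(c(OC)c1Oc1ccc(-c3cc(=O)c4c(OCc5ccccc5)cc(OCc5ccccc5)cc4o3)cc1)C(=O)C[C@@H](c1ccc(OCc3ccccc3)cc1)O2 | intermediate
18 | (2S)-6-[4-(5,7-dihydroxy-4-oxo-4H-chromen-2-yl)phenoxy]-5-hydroxy-2-(4-hydroxyphenyl)-7-methoxychroman-4-one | COc1cc2c(c(O)c1Oc1ccc(-c3cc(=O)c4c(O)cc(O)cc4o3)cc1)C(=O)C[C@@H](c1ccc(O)cc1)O2 | target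

## Summary

Total step count: 11.
Longest linear sequence: 9 steps (steps 2, 3, 4, 5, 6, 8, 9, 10, 11, from syringaldehyde).

## Steps most likely to fail

**1. Step 8 (key step).** Several processes can defeat it:
- poor facial discrimination at C2 if the large biaryl-ether substituent does not sit in the chiral pocket;
- a racemic background path, because the very electron-rich acetal ionises so easily that the protonated pyranone carbonyl of the flavone or adventitious acid can act as an achiral catalyst;
- sequestration of the catalyst by that basic carbonyl;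
- erosion of enantiopurity by reversible O1–C2 ionisation;
- cationic oligomerisation of the styrene.

The fallback moves stereocontrol from catalysis to separation and uses the established reaction type. It sets out from 10 and 12. The cycloaddition is run with an achiral acid (HC(OMe)3, catalytic TfOH, CH2Cl2, −20 °C) and should give the racemic cis-(2S*,4S*)-4-methoxyflavan F1. The enantiomers are separated by preparative chromatography on a chiral stationary phase (amylose tris(3,5-dimethylphenylcarbamate)), and the (2S,4S) antipode comes back to the route as 15.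

**2. Step 2.** The hindered, weakly nucleophilic 2,6-dimethoxy-4-formylphenoxide may substitute slowly at a fluoroarene that is only moderately activated by an ester, while acyl transfer and ester cleavage compete at 120 °C.

The fallback replaces SNAr by metal-free arylation with a diaryliodonium salt and sets out from 3. Methyl 4-iodobenzoate is oxidised with mCPBA and TsOH·H2O in MeCN and trapped with 1,3,5-trimethoxybenzene to give [4-(methoxycarbonyl)phenyl](2,4,6-trimethoxyphenyl)iodonium tosylate F2. The phenoxide of 3 (K2CO3, toluene, 50 °C) should then take up the electron-poor aryl group selectively, which comes back to the route as 5.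

**3. Step 11.** Possible failures are:
- loss of selectivity between the chelated 5-OMe and the 7-OMe;
- incomplete debenzylation or C-benzylation of the electron-rich rings;
- Lewis-acid opening of O1–C2, which would racemise C2.

The fallback stages the deprotection and sets out from 17. Hydrogenolysis (H2, Pd/C, EtOAc–THF, rt) removes the three benzyl ethers under neutral conditions to give the 5-O-methyl triphenol F3. Chelation-controlled demethylation peri to the C4 carbonyl with MgI2 etherate (THF–toluene, 50 °C) then comes back to the route as 18.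

## Further compounds

F1 | step 8 | racemic cis-(2S*,4S*)-2-[4-(benzyloxy)phenyl]-6-{4-[5,7-bis(benzyloxy)-4-oxo-4H-chromen-2-yl]phenoxy}-4,5,7-trimethoxychromane | COc1cc2c(c(OC)c1Oc1ccc(-c3cc(=O)c4c(OCc5ccccc5)cc(OCc5ccccc5)cc4o3)cc1)C(OC)CC(c1ccc(OCc3ccccc3)cc1)O2
F2 | step 2 | [4-(methoxycarbonyl)phenyl](2,4,6-trimethoxyphenyl)iodonium 4-methylbenzenesulfonate | COC(=O)c1ccc([I+]c2c(OC)cc(OC)cc2OC)cc1.Cc1ccc(S(=O)(=O)[O-])cc1
F3 | step 11 | (2S)-6-[4-(5,7-dihydroxy-4-oxo-4H-chromen-2-yl)phenoxy]-2-(4-hydroxyphenyl)-5,7-dimethoxychroman-4-one | COc1cc2c(c(OC)c1Oc1ccc(-c3cc(=O)c4c(O)cc(O)cc4o3)cc1)C(=O)C[C@@H](c1ccc(O)cc1)O2
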